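**Plan**

1. Rings are lettered A (gem-dimethyl dienone end) to F (C-methylated aromatic end); the target is achiral, so no stereochemistry has to be set.
2. First cut: one C–CH3 bond at the sp3 carbon of ring A. This leaves a six-ring chain that is mirror-symmetric about the CH2 between rings C and D, with a C-methyl phloroglucinol ring at each end.
3. Second cut, made twice: the bond from the B/C bridge CH2 to ring B and from the D/E bridge CH2 to ring E. Both CH2 carbons sit ortho to hydroxyls of rings C and D and are carried there as CH2NMe2 arms, while rings B and E each offer one ring C–H flanked by two OH.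
4. Remaining cuts: the C/D, A/B-type and E/F CH2–aryl bonds and the aryl–C(=O) bonds, back to phloroglucinol, 2-methylphloroglucinol, butanoyl chloride, formaldehyde and Eschenmoser's salt.
5. Forward: two acylated monomers; then the ring C–ring D core (CH2O, two aminomethylations) and the outer dimer (one Mannich-base coupling); then the chain is joined from the centre outward in one double coupling (no ring forms); a single C-methylation finally turns one end into ring A.

Key step: step 7

Remark: polyphenols and dienones are drawn as one enol tautomer, and Mannich bases as neutral amino phenols although they exist largely as zwitterions.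

**Route**

Step 1
Reactants: 1 phloroglucinol; 2 butanoyl chloride
Product: 3 1-(2,4,6-trihydroxyphenyl)butan-1-one (butanoylphloroglucinol)
Conditions: AlCl3 (3.5 equiv), PhNO2–CH2Cl2, 0 to 40 °C; then ice, 1 M HCl
Reagents that add atoms: none
Why: Friedel–Crafts C-acylation of the electron-rich triol, whose three ring carbons are equivalent, should stop at the mono-ketone because the chelated acyl group deactivates the ring.

Step 2
Reactants: 4 2-methylbenzene-1,3,5-triol; 2 butanoyl chloride
Product: 5 1-(2,4,6-trihydroxy-3-methylphenyl)butan-1-one
Conditions: AlCl3 (3.5 equiv), PhNO2–CH2Cl2, 0 to 40 °C; then ice, 1 M HCl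
Reagents that add atoms: none
Why: Friedel–Crafts acylation at one of the two equivalent free ring carbons of 4 can give only one regioisomer.

Step 3
Reactants: 3 butanoylphloroglucinol (two molecules per bridge, used in large excess)
Product: 8 bis(3-butanoyl-2,4,6-trihydroxyphenyl)methane (ring C–ring D core dimer), via hydroxymethyl monomer 6 (not isolated), via monomer quinone methide 7 (not isolated)
Conditions: 37% aq CH2O (0.25 equiv), 1% aq KOH, 0 °C to rt, short contact; then 1 M HCl; excess 3 recovered
Reagents that add atoms: formaldehyde, C=O
Why: Lederer–Manasse hydroxymethylation of the phenoxide of 3 gives 6, which loses hydroxide to quinone methide 7 that is trapped by a free ring carbon of a second phenoxide (phenol–formaldehyde condensation as used for methylene-bis-acylphloroglucinols); the excess of 3 and the short contact time are meant to stop the chain at the dimer.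

Step 4
Reactants: 8 core dimer; 9 Eschenmoser's salt (dimethylmethyleneiminium iodide)
Product: 11 bis[3-butanoyl-5-(dimethylaminomethyl)-2,4,6-trihydroxyphenyl]methane (core bis-Mannich base), via core mono-Mannich base 10 (not isolated)
Conditions: 9 (2.2 equiv), Et3N (2.2 equiv), CH2Cl2–MeCN, 0 °C, 8 added to the iminium salt; neutral work-up
Reagents that add atoms: none
Why: Mannich aminomethylation with a preformed iminium salt takes place at the one remaining ring C–H of each ring, and inverse addition at 0 °C keeps free 8 away from the product so that no premature quinone methide coupling should occur.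

Step 5
Reactants: 5 methylated ketone; 9 Eschenmoser's salt
Product: 12 1-[3-(dimethylaminomethyl)-2,4,6-trihydroxy-5-methylphenyl]butan-1-one
Conditions: 9 (1.05 equiv), Et3N (1.05 equiv), CH2Cl2, 0 °C to rt
Reagents that add atoms: none
Why: Mannich aminomethylation of 5 has only one ring C–H available, so a single mono-Mannich base is expected.

Step 6
Reactants: 12 Mannich base of the methylated monomer; 3 butanoylphloroglucinol (excess)
Product: 14 (3-butanoyl-2,4,6-trihydroxyphenyl)(3-butanoyl-2,4,6-trihydroxy-5-methylphenyl)methane (outer dimer with one free ring carbon), via methyl-monomer quinone methide 13 (not isolated)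
Conditions: 3 (4 equiv), NaOAc (0.2 equiv), 1,4-dioxane, 70 °C, N2 sweep; excess 3 recovered
Reagents that add atoms: none
Why: Thermal E1cB loss of dimethylamine from the ortho-hydroxybenzylamine 12 gives quinone methide 13, which is captured by a free ring carbon of the phenoxide of 3 (Mannich-base alkylation of an acylphloroglucinol); 12 has no free ring carbon and cannot self-condense, and the excess of 3 suppresses a second alkylation of 14.

Step 7
Reactants: 11 core bis-Mannich base; 14 outer dimer (two equivalents react)
Product: 18 symmetric six-ring chain capped by two C-methylated rings, via core mono-quinone methide 15 (not isolated), via four-ring Mannich base 16 (not isolated), via four-ring quinone methide 17 (not isolated)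
Conditions: 14 (2.3 equiv), NaOAc (0.2 equiv), degassed 1,4-dioxane, 65–70 °C, slow addition of 11, N2 sweep; then dilute aq HCl wash
Reagents that add atoms: none
Why: Each CH2NMe2 arm of 11 sits ortho to an ionised ring hydroxyl, so warming expels dimethylamine by an E1cB path to give ortho-quinone methide 15, whose exocyclic CH2 is attacked by the phenoxide of 14 through its only unsubstituted ring carbon, and tautomerisation restores the aromatic ring; the four-ring Mannich base 16 then repeats the sequence through 17 at the second arm. The closest known reaction type is the Mannich-base (ortho-quinone methide) alkylation that joins two acylphloroglucinols through one CH2, here carried out twice on one core. No ring is closed and no stereocentre is created, so neither a mode of closure nor facial control has to be settled; the two new bonds are the CH2–aryl bonds to the free ring carbons of the two outer dimers. The selectivity needed is cross-coupling over homo-coupling and C- over O-alkylation: 11 has no free ring carbon and 14 has no latent electrophile, so only the 1:2 adduct can arise, and any O-adduct should revert to the quinone methide under the conditions. Slow addition of 11 to an excess of 14 keeps the quinone methide away from a second core molecule, and the moderate temperature with removal of dimethylamine is meant to avoid ipso attack and redistribution of existing CH2 bridges. Because both arms and both nucleophiles are identical, the double coupling can give only the symmetric chain 18.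

Step 8
Reactants: 18 symmetric six-ring chain
Product: 19 target CNP0309827.0
Conditions: NaOMe (7 equiv), MeI (1.0 equiv), MeOH, 0 °C, stopped at partial conversion; 1 M HCl; recovered 18 resubmitted
Reagents that add atoms: iodomethane, CI
Why: C-methylation of a phloroglucinol polyanion with iodomethane is the known conversion of a C-methyl acylphloroglucinol into its gem-dimethyl dienone; in 18 every ring carbon is substituted and only the two terminal methyl-bearing carbons are unhindered, so one equivalent of MeI should dearomatise one end to ring A, and no stereocentre arises because the new quaternary carbon carries two identical methyls.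

**Compound list**

1 | phloroglucinol (benzene-1,3,5-triol) | Oc1cc(O)cc(O)c1 | starting material
2 | butanoyl chloride | CCCC(Cl)=O | starting material
3 | 1-(2,4,6-trihydroxyphenyl)butan-1-one | CCCC(=O)c1c(O)cc(O)cc1O | intermediate
4 | 2-methylbenzene-1,3,5-triol | Cc1c(O)cc(O)cc1O | starting material
5 | 1-(2,4,6-trihydroxy-3-methylphenyl)butan-1-one | CCCC(=O)c1c(O)cc(O)c(C)c1O | intermediate
6 | 1-[2,4,6-trihydroxy-3-(hydroxymethyl)phenyl]butan-1-one | CCCC(=O)c1c(O)cc(O)c(CO)c1O | intermediate (not isolated)
7 | ortho-quinone methide formed from 6 by loss of water | C=C1C(=O)C(C(=O)CCC)=C(O)C=C1O | intermediate (not isolated)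
8 | bis(3-butanoyl-2,4,6-trihydroxyphenyl)methane, ring C–ring D core dimer | CCCC(=O)c1c(O)cc(O)c(Cc2c(O)cc(O)c(C(=O)CCC)c2O)c1O | intermediate
9 | Eschenmoser's salt, dimethylmethyleneiminium iodide | C=[N+](C)C.[I-] | starting material
10 | core dimer carrying one CH2NMe2 arm | CCCC(=O)c1c(O)c(CN(C)C)c(O)c(Cc2c(O)cc(O)c(C(=O)CCC)c2O)c1O | intermediate (not isolated)
11 | bis[3-butanoyl-5-(dimethylaminomethyl)-2,4,6-trihydroxyphenyl]methane, core bis-Mannich base | CCCC(=O)c1c(O)c(CN(C)C)c(O)c(Cc2c(O)c(CN(C)C)c(O)c(C(=O)CCC)c2O)c1O | intermediate
12 | 1-[3-(dimethylaminomethyl)-2,4,6-trihydroxy-5-methylphenyl]butan-1-one | CCCC(=O)c1c(O)c(C)c(O)c(CN(C)C)c1O | intermediate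
13 | ortho-quinone methide formed from 12 by loss of dimethylamine | C=C1C(=O)C(C(=O)CCC)=C(O)C(C)=C1O | intermediate (not isolated)
14 | (3-butanoyl-2,4,6-trihydroxyphenyl)(3-butanoyl-2,4,6-trihydroxy-5-methylphenyl)methane, outer dimer | CCCC(=O)c1c(O)cc(O)c(Cc2c(O)c(C)c(O)c(C(=O)CCC)c2O)c1O | intermediate
15 | core mono-quinone methide, still carrying the second CH2NMe2 arm | C=C1C(=O)C(C(=O)CCC)=C(O)C(Cc2c(O)c(CN(C)C)c(O)c(C(=O)CCC)c2O)=C1O | intermediate (not isolated)
16 | four-ring chain (one outer dimer joined to the core) with one CH2NMe2 arm left | CCCC(=O)c1c(O)c(C)c(O)c(Cc2c(O)c(C(=O)CCC)c(O)c(Cc3c(O)c(C(=O)CCC)c(O)c(Cc4c(O)c(CN(C)C)c(O)c(C(=O)CCC)c4O)c3O)c2O)c1O | intermediate (not isolated)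
17 | ortho-quinone methide formed from 16 by loss of dimethylamine | CCCC(=O)c1c(O)c(C)c(O)c(Cc2c(O)c(C(=O)CCC)c(O)c(Cc3c(O)c(C(=O)CCC)c(O)c(CC4=C(O)C(=C)C(=O)C(C(=O)CCC)=C4O)c3O)c2O)c1O | intermediate (not isolated)
18 | symmetric six-ring chain: four CH2-linked butanoylphloroglucinol rings capped at each end, through CH2, by a 3-butanoyl-2,4,6-trihydroxy-5-methylphenyl ring | CCCC(=O)c1c(O)c(C)c(O)c(Cc2c(O)c(C(=O)CCC)c(O)c(Cc3c(O)c(C(=O)CCC)c(O)c(Cc4c(O)c(C(=O)CCC)c(O)c(Cc5c(O)c(C(=O)CCC)c(O)c(Cc6c(O)c(C)c(O)c(C(=O)CCC)c6O)c5O)c4O)c3O)c2O)c1O | intermediate
19 | CNP0309827.0: as 18, but one terminal ring is the 5-butanoyl-2,4-dihydroxy-3,3-dimethyl-6-oxocyclohexa-1,4-dien-1-yl ring A | CCCC(=O)C1=C(O)C(C)(C)C(O)=C(Cc2c(O)c(Cc3c(O)c(Cc4c(O)c(Cc5c(O)c(Cc6c(O)c(C)c(O)c(C(=O)CCC)c6O)c(O)c(C(=O)CCC)c5O)c(O)c(C(=O)CCC)c4O)c(O)c(C(=O)CCC)c3O)c(O)c(C(=O)CCC)c2O)C1=O | target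

**Step count**

Total steps: 8.
Longest linear sequence: 5 steps (steps 1, 3, 4, 7, 8 from phloroglucinol; the branch through steps 2, 5, 6, 7, 8 is equally long).

**Steps most likely to fail**

Step 8. The methylation may lose control of site and count: both C-methylated ends may be alkylated, alkylation may occur at bridge-bearing carbons or on oxygen, and the CH2 bridges may redistribute in the strongly basic medium. The fallback introduces the second methyl before the chain is assembled; it sets out from 5 and returns to the route at 19. Ketone 5 would be C-methylated (MeI, NaOMe, MeOH) to 2-butanoyl-3,5-dihydroxy-4,4-dimethylcyclohexa-2,5-dien-1-one F1, which is separable from over- and regio-methylated monomers at this small scale of structure. Aminomethylation of its single ring C–H with 9 and Et3N should give the Mannich base F2. Warming F2 with excess 3 in dioxane should release the dienone quinone methide F3, whose capture by 3 gives the ring A–ring B dimer F4 with one free carbon on ring B. The bis-Mannich base 11 would then be heated with one equivalent of 14 to the stage of the four-ring Mannich base 16, and one equivalent of F4 added, so that quinone methide 17 is captured by ring B and 19 forms directly. The outcome is statistical, but the three possible six-ring chains differ in their number of dienone ends, and no six-ring chain is exposed to methoxide.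

Step 7. The double coupling may stall after the first arm has reacted, the quinone methide may attack a substituted ring carbon of another core molecule, and the bridges may redistribute on the prolonged heating needed for the second arm. The fallback reverses the polarity of the coupling; it sets out from 14 and returns at 18. The free ring carbon of 14 would be aminomethylated with 9 and Et3N to the outer-dimer Mannich base F5. Two equivalents of F5 would be heated with the core dimer 8, which offers one free carbon on each ring. Each outer-dimer quinone methide F6 is then captured by 8, first to the four-ring chain F7 with one free carbon and then to 18. Here too neither partner can self-condense, and the two nucleophilic sites lie on separate rings.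

Step 3. The condensation may run past the dimer, because 8 still has two nucleophilic ring carbons and competes with 3 for the quinone methide. The fallback builds the diarylmethane before the acyl groups; it sets out from 1 and returns at 8. Phloroglucinol 1 in large excess would be condensed with formaldehyde (dilute aq HCl, rt) to bis(2,4,6-trihydroxyphenyl)methane F8. A twofold Houben–Hoesch reaction with butanenitrile (ZnCl2, HCl gas, Et2O, 0 °C) should give the bis(ketiminium chloride) F9, one acyl equivalent per ring because the iminium group deactivates its ring. Hydrolysis in warm water then gives 8.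

**Further compounds**

F1 | step 8 | 2-butanoyl-3,5-dihydroxy-4,4-dimethylcyclohexa-2,5-dien-1-one (butanoylfilicinic acid) | CCCC(=O)C1=C(O)C(C)(C)C(O)=CC1=O
F2 | step 8 | 2-butanoyl-6-(dimethylaminomethyl)-3,5-dihydroxy-4,4-dimethylcyclohexa-2,5-dien-1-one | CCCC(=O)C1=C(O)C(C)(C)C(O)=C(CN(C)C)C1=O
F3 | step 8 | quinone methide formed from F2 by loss of dimethylamine | CCCC(=O)C1=C(O)C(C)(C)C(=O)C(=C)C1=O
F4 | step 8 | ring A–ring B dimer: butanoylfilicinic acid joined through CH2 to butanoylphloroglucinol, one free ring carbon | CCCC(=O)C1=C(O)C(C)(C)C(O)=C(Cc2c(O)cc(O)c(C(=O)CCC)c2O)C1=O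
F5 | step 7 | outer dimer 14 carrying CH2NMe2 on its formerly free ring carbon | CCCC(=O)c1c(O)c(CN(C)C)c(O)c(Cc2c(O)c(C)c(O)c(C(=O)CCC)c2O)c1O
F6 | step 7 | quinone methide formed from F5 by loss of dimethylamine | C=C1C(=O)C(C(=O)CCC)=C(O)C(Cc2c(O)c(C)c(O)c(C(=O)CCC)c2O)=C1O
F7 | step 7 | four-ring chain (one outer dimer joined to core dimer 8) with one free ring carbon | CCCC(=O)c1c(O)c(C)c(O)c(Cc2c(O)c(C(=O)CCC)c(O)c(Cc3c(O)c(C(=O)CCC)c(O)c(Cc4c(O)cc(O)c(C(=O)CCC)c4O)c3O)c2O)c1O
F8 | step 3 | bis(2,4,6-trihydroxyphenyl)methane | Oc1cc(O)c(Cc2c(O)cc(O)cc2O)c(O)c1
F9 | step 3 | bis(ketiminium chloride) of the core dimer | CCCC(=[NH2+])c1c(O)cc(O)c(Cc2c(O)cc(O)c(C(CCC)=[NH2+])c2O)c1O.[Cl-].[Cl-]
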